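**Strategy.** Both rings are cut at the two ring bonds that flank each C(OH)–CMe2–C(OH) triad. This returns every triad to a dimethylmalonate and leaves one open C13 chain: the bridging CH2, the two ring carbons it joins and the adjacent ring C=O carbons form a glutaryl unit capped by two 3-methylbutan-2-ones. The key step turns this bis-1,3-diketone into a tetraanion whose two diketone units each condense twice with a non-enolisable malonate diester (Claisen, then Dieckmann), forming four C–C bonds and closing rings A and B around a bridge already in place. It exploits the symmetry about the CH2 bridge and the blocked CMe2 carbons.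

Key step: step 3

Remarks: the target is drawn as one enol tautomer and has no stereocentre; its tautomers interconvert and count as the same compound. Ring A and ring B are the two identical trione rings. Locants C2 to C12 refer to the tridecane chain of compound 7. LiN(iPr)2 (lithium diisopropylamide) is taken from a commercial solution.

Step 1
Reactants: 1 glutaryl dichloride; 2 N,O-dimethylhydroxylamine hydrochloride (2.2 equiv)
Product: 3 N1,N5-dimethoxy-N1,N5-dimethylpentanediamide (bis-Weinreb amide)
Conditions: K2CO3 (5 equiv), H2O/CH2Cl2, 0 °C to rt
Reagents that add atoms: none
Why: Twofold Schotten–Baumann N-acylation, in which the amine freed from its hydrochloride by carbonate should take both acyl chloride groups (one molecule of 2 per C(=O)Cl group) much faster than water does, and the tertiary amide formed cannot close to an imide; no stereocentre is formed.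

Step 2
Reactants: 3 N1,N5-dimethoxy-N1,N5-dimethylpentanediamide; 4 3-methylbutan-2-one (4.4 equiv)
Product: 7 2,12-dimethyltridecane-3,5,9,11-tetraone, via lithium enolate 5 (not isolated), via dilithium bis-adduct 6 (not isolated)
Conditions: LiN(iPr)2 (4.4 equiv), THF, -78 °C; then 3, -78 to 0 °C; 1 M HCl
Reagents that add atoms: none
Why: Claisen-type C-acylation of a kinetic lithium enolate by a Weinreb amide: the amide base at -78 °C deprotonates 4 on the methyl side, each amide carbonyl takes up one enolate to give a lithium-chelated tetrahedral adduct that releases the 1,3-diketone only on acidic quench (any diketone formed earlier is held as its inert enolate by the second equivalent of 5), so over-addition and ring closure onto the second amide should both be suppressed; no stereocentre is formed.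

Step 3
Reactants: 7 2,12-dimethyltridecane-3,5,9,11-tetraone; 8 dimethyl 2,2-dimethylmalonate (8 equiv)
Product: 11 2,2'-methylenebis[3,5-dihydroxy-4,4-dimethyl-6-(2-methylpropanoyl)cyclohexa-2,5-dien-1-one] (target), via tetralithium tetraenolate 9 (not isolated), via open-chain bis(triketo ester) 10 (not isolated)
Conditions: LiN(iPr)2 (6.5 equiv), THF, -78 to 0 °C; cannulate into 8, THF, -78 °C, then rt to 45 °C; 2 M HCl
Reagents that add atoms: none
Why: Proposed new method: LiN(iPr)2 converts each 1,3-diketone unit of 7 into its 1,3-dianion (C4/C10 first, then the glutaryl CH2 groups C6/C8) to give 9, whose hard terminal carbanions C6 and C8 each attack one ester carbonyl of a molecule of 8, a diester with no alpha-hydrogen that cannot be enolised, while the surplus base removes the now acidic C6-H and C8-H so that 10 exists only as its tetralithium polyenolate; on warming, the doubly carbonyl-flanked carbanions C4 and C10 attack the remaining ester of their own malonyl arm. The closest known reaction types are the terminal (gamma) acylation of 1,3-diketone dianions by esters to 1,3,5-triketones and the Claisen or Dieckmann cyclisation of 3,5,7-triketo esters to acylphloroglucinols and syncarpic-acid-type triones; what is new is running both in tandem, twice, on one tetraanion. Ring A (C4, C5, C6 and one C(=O)-CMe2-C(=O) unit) and ring B (C10, C9, C8 and the second such unit) each close by a 6-exo-trig Dieckmann acyl substitution helped by the gem-dimethyl (Thorpe-Ingold) effect, and each leaves the flask as a doubly enolised vinylogous-acid dianion, which makes closure irreversible and shields the CMe2-flanked diketone from retro-Claisen attack by LiOMe. No stereocentre is created, since C6 and C8 of 10 are enolate carbons that end as sp2 ring carbons. The step needs deprotonation at the glutaryl CH2 groups and not at the isopropyl CH (secured by the kinetic preference of the amide base for the less substituted gamma-position), intermolecular acylation of both termini before a free terminal carbanion can attack the malonyl arm across the bridge or a second chain can attack the same malonate (addressed by cannulating 9 into a large excess of 8 at -78 °C), and C- over O-acylation in the closure (secured because an enol lactone reopens under LiOMe whereas the carbocycle is trapped as its dianion).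

Compound list
1 | glutaryl dichloride (pentanedioyl dichloride) | ClC(=O)CCCC(=O)Cl | starting material
2 | N,O-dimethylhydroxylamine hydrochloride | CNOC.Cl | starting material
3 | N1,N5-dimethoxy-N1,N5-dimethylpentanediamide | CON(C)C(=O)CCCC(=O)N(C)OC | intermediate
4 | 3-methylbutan-2-one | CC(C)C(C)=O | starting material
5 | lithium 3-methylbut-1-en-2-olate (kinetic enolate of 4, not isolated) | C=C(O[Li])C(C)C | intermediate
6 | dilithium 5,9-bis[methoxy(methyl)amino]-2,12-dimethyl-3,11-dioxotridecane-5,9-bis(olate) (tetrahedral bis-adduct, not isolated; the two carbinol centres are unassigned and are lost on quench) | CC(C)C(=O)CC(O[Li])(CCCC(O[Li])(CC(=O)C(C)C)N(C)OC)N(C)OC | intermediate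
7 | 2,12-dimethyltridecane-3,5,9,11-tetraone | CC(C)C(=O)CC(=O)CCCC(=O)CC(=O)C(C)C | intermediate
8 | dimethyl 2,2-dimethylmalonate | COC(=O)C(C)(C)C(=O)OC | starting material
9 | tetralithium 2,12-dimethyltrideca-3,5,8,10-tetraene-3,5,9,11-tetrakis(olate) (tetraanion of 7, not isolated; enolate geometries undefined) | CC(C)C(O[Li])=CC(O[Li])=CCC=C(O[Li])C=C(O[Li])C(C)C | intermediate
10 | dimethyl 2,2,8,8-tetramethyl-4,6-bis(4-methyl-3-oxopentanoyl)-3,7-dioxononanedioate (drawn as keto tautomer; present only as its tetralithium polyenolate, so the two methine carbons carry no configuration; not isolated) | CC(C)C(=O)CC(=O)C(CC(C(=O)CC(=O)C(C)C)C(=O)C(C)(C)C(=O)OC)C(=O)C(C)(C)C(=O)OC | intermediate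
11 | 2,2'-methylenebis[3,5-dihydroxy-4,4-dimethyl-6-(2-methylpropanoyl)cyclohexa-2,5-dien-1-one] (no stereocentre) | CC(C)C(=O)C1=C(O)C(C)(C)C(O)=C(CC2=C(O)C(C)(C)C(O)=C(C(=O)C(C)C)C2=O)C1=O | target

Total step count: 3
Longest linear sequence: 3 steps (1 to 3 to 7 to 11)

Steps most likely to fail

1. Step 3 (Proposed new method). Three processes threaten it:
   - After the first acylation, the still free terminal carbanion on the other side of the bridge may close onto the pendant ester. This would form a carbocycle through C6, C7 and C8 instead of ring A.
   - Proton transfer from the newly acylated half may quench unreacted terminal carbanions and leave one diketone unit untouched.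
   - Dieckmann closure may stall at the open polyenolate, or LiOMe may cut the non-enolisable CMe2-flanked keto ester by retro-Claisen cleavage. If only the last ring closures lag, the crude product can be treated with NaOMe in MeOH.

   Fallback by known chemistry, which gives up the two-directional ring construction. It sets out from 4 (with 8 as the malonyl source) and returns at 11. Claisen condensation of 4 with ethyl acetate (NaH, THF) gives 5-methylhexane-2,4-dione F1. Its 1,3-dianion (LiN(iPr)2, 3 equiv, THF, 0 °C) is acylated at the terminal methyl by excess 8 to give methyl 2,2,8-trimethyl-3,5,7-trioxononanoate F2. NaOMe in MeOH closes F2 by Dieckmann condensation to isobutyrylfilicinic acid F3. Two molecules of F3 are then joined at their free ring CH by aqueous formaldehyde with KOH (Knoevenagel condensation followed by Michael addition of the second ring), which delivers 11. No tetraanion is involved and the bridge is made last.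

2. Step 2. The second acylation may stay incomplete, the enolate may equilibrate to the more substituted isomer on warming, or the base may attack the Weinreb amide itself (alpha-deprotonation, or elimination of formaldehyde from the N-OMe group).

   Fallback that replaces the enolate by a non-enolisable carbon nucleophile. It sets out from 3 and returns at 7. Addition of the lithium acetylide of 3-methylbut-1-yne (n-BuLi, THF, -78 to 0 °C) to both amide groups gives 2,12-dimethyltrideca-3,10-diyne-5,9-dione F4. Conjugate addition of pyrrolidine (EtOH, rt) gives the bis-enaminone 2,12-dimethyl-3,11-di(pyrrolidin-1-yl)trideca-3,10-diene-5,9-dione F5. Hydrolysis with aqueous HCl in THF gives 7.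

3. Step 1. Hydrolysis of the bis(acid chloride) in the two-phase medium may compete with amidation, so that one end stops at the carboxylic acid.

   Fallback without an acid chloride. It sets out from 2 and returns at 3. Glutaric acid is activated with 1,1'-carbonyldiimidazole (CH2Cl2, rt) to 1,5-di(1H-imidazol-1-yl)pentane-1,5-dione F6, which is treated in the same flask with 2 to give 3.

Further compounds
F1 | step 3 | 5-methylhexane-2,4-dione | CC(C)C(=O)CC(C)=O
F2 | step 3 | methyl 2,2,8-trimethyl-3,5,7-trioxononanoate | COC(=O)C(C)(C)C(=O)CC(=O)CC(=O)C(C)C
F3 | step 3 | isobutyrylfilicinic acid, 3,5-dihydroxy-4,4-dimethyl-2-(2-methylpropanoyl)cyclohexa-2,5-dien-1-one | CC(C)C(=O)C1=C(O)C(C)(C)C(O)=CC1=O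
F4 | step 2 | 2,12-dimethyltrideca-3,10-diyne-5,9-dione | CC(C)C#CC(=O)CCCC(=O)C#CC(C)C
F5 | step 2 | 2,12-dimethyl-3,11-di(pyrrolidin-1-yl)trideca-3,10-diene-5,9-dione (alkene geometry not controlled, both isomers hydrolyse to 7) | CC(C)C(=CC(=O)CCCC(=O)C=C(C(C)C)N1CCCC1)N1CCCC1
F6 | step 1 | 1,5-di(1H-imidazol-1-yl)pentane-1,5-dione | O=C(CCCC(=O)n1ccnc1)n1ccnc1
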